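**Retrosynthetic overview**

- The enal on ring D is carried as a nitrile (i-Bu2AlH, then Wittig formyl-olefination). The two erythro aryl-glycerol ether units are cut at their benzylic C–C bonds by auxiliary-controlled syn-aldol reactions of aryloxyacetyl imides, each followed by Mitsunobu inversion of the benzylic carbinol and LiBH4 cleavage. The union is convergent: ring C imide plus ring A/B aldehyde.
- The dihydrofuran ring is the only ring made; the four benzene rings are bought. It is closed in one flask from an erythro epoxy alcohol and a fluoro-iodo-arene: SNAr forms the aryl C7a–O1 bond, then iodine–lithium exchange and epoxide opening form the aryl C3a–C3 bond.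
- Enabling feature: on ring D the carbon bearing the ring oxygen (C7a) is para to the C5 side-chain carbon and ortho to C3a. With C5 held as C≡N, fluorine on C7a is an SNAr nucleofuge and iodine on C3a is the carbanion handle.
- C3 with its CH2–O is carried as a terminal epoxide. Its erythro relation to the benzylic carbinol (Sharpless kinetic resolution) becomes the trans-2,3 relation by inversion at C3.

Key step: step 5

Remark: rings are lettered A (guaiacyl), B and C (syringyl) and D (benzo ring of the dihydrobenzofuran, benzofuran locants); TBS = tert-butyldimethylsilyl; the compounds marked "starting material" in the list are assumed to be catalogue items.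

**Route**

Step 1
Reactants: 1 4-amino-3-methoxybenzonitrile
Product: 2 4-amino-3-iodo-5-methoxybenzonitrile
Conditions: N-iodosuccinimide, CF3CO2H (cat.), MeCN, rt
Reagents that add atoms: N-iodosuccinimide, O=C1CCC(=O)N1I
Why: Electrophilic aromatic iodination, directed by the amino group to its only free ortho position.

Step 2
Reactants: 2 4-amino-3-iodo-5-methoxybenzonitrile
Product: 4 4-fluoro-3-iodo-5-methoxybenzonitrile, via arenediazonium fluoride 3 (not isolated)
Conditions: NaNO2, HF·pyridine, 0 °C; then 80 °C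
Reagents that add atoms: hydrogen fluoride (as its pyridine complex), F
Why: Diazotisation followed by thermal fluoro-dediazoniation (Balz–Schiemann-type reaction in HF·pyridine) should replace NH2 by F without touching iodide or nitrile.

Step 3
Reactants: 5 4-(benzyloxy)-3,5-dimethoxybenzaldehyde
Product: 6 rac-1-[4-(benzyloxy)-3,5-dimethoxyphenyl]prop-2-en-1-ol
Conditions: vinylmagnesium bromide, THF, −78 → 0 °C; aq. NH4Cl
Reagents that add atoms: vinylmagnesium bromide, C=C[Mg]Br
Why: Grignard 1,2-addition to a non-enolisable aldehyde; the racemic carbinol is resolved in the next step.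

Step 4
Reactants: 6 rac-1-[4-(benzyloxy)-3,5-dimethoxyphenyl]prop-2-en-1-ol
Product: 7 (S)-[4-(benzyloxy)-3,5-dimethoxyphenyl][(2R)-oxiran-2-yl]methanol (erythro)
Conditions: Ti(OiPr)4 (cat.), L-(+)-diisopropyl tartrate, t-BuOOH (just under half an equivalent), 4 Å MS, CH2Cl2, −20 °C
Reagents that add atoms: tert-butyl hydroperoxide, CC(C)(C)OO
Why: Sharpless kinetic resolution: with the L-(+)-tartrate the (R)-carbinol should be epoxidised fast and erythro-selectively, so the tartrate fixes the oxirane carbon as R and the surviving carbinol as S, while (S)-6 stays behind.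

Step 5
Reactants: 7 (S)-[4-(benzyloxy)-3,5-dimethoxyphenyl][(2R)-oxiran-2-yl]methanol; 4 4-fluoro-3-iodo-5-methoxybenzonitrile
Product: 10 (2R,3S)-2-[4-(benzyloxy)-3,5-dimethoxyphenyl]-3-(hydroxymethyl)-7-methoxy-2,3-dihydro-1-benzofuran-5-carbonitrile, via aryl oxiranylmethyl ether 8 (not isolated), via aryllithium 9 (not isolated)
Conditions: 7 + 4, THF, KN(SiMe3)2 added last, −78 → 0 °C; same flask, high dilution, −100 °C, t-BuLi (3 equiv); → −40 °C; aq. NH4Cl
Reagents that add atoms: none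
Why: The potassium alkoxide of 7 adds to the fluorine-bearing carbon of 4 (para to the nitrile, flanked by inductively withdrawing iodine and methoxy) and loss of fluoride from the Meisenheimer adduct forms the aryl–oxygen bond (SNAr etherification). Iodine–lithium exchange then makes the neighbouring ring carbon an aryllithium that opens the tethered oxirane at its internal carbon and forms the aryl–C3 bond; this is a Parham-type cyclization, with the closest known case being ortho-lithiated aryl glycidyl ethers closing to 2,3-dihydrobenzofuran-3-methanols. The dihydrofuran ring closes in the 5-exo-tet mode (exo opening of the epoxide), which the collinear SN2 trajectory and a halide-poor lithium medium should favour over 6-endo attack at the CH2 terminus. C2 is carried over unchanged from the carbinol of 7, and C3 arises by inversion of the (R)-oxirane carbon, so the erythro epoxy alcohol should map onto the trans (2R,3S) ring with the hydroxymethyl group already free. The step needs O-arylation to outrun Payne isomerisation of the epoxy alkoxide (base added last to the strongly activated fluoroarene at low temperature) and exchange to outrun attack on the nitrile (−100 °C, dilution).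

Step 6
Reactants: 10 (2R,3S)-2-[4-(benzyloxy)-3,5-dimethoxyphenyl]-3-(hydroxymethyl)-7-methoxy-2,3-dihydro-1-benzofuran-5-carbonitrile
Product: 11 (2R,3S)-2-[4-(benzyloxy)-3,5-dimethoxyphenyl]-3-{[(tert-butyldimethylsilyl)oxy]methyl}-7-methoxy-2,3-dihydro-1-benzofuran-5-carbonitrile
Conditions: TBSCl, imidazole, DMF, rt
Reagents that add atoms: tert-butyldimethylsilyl chloride, CC(C)(C)[Si](C)(C)Cl
Why: Standard silylation of the primary alcohol, which would otherwise consume the boron and Mitsunobu reagents later.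

Step 7
Reactants: 11 (2R,3S)-2-[4-(benzyloxy)-3,5-dimethoxyphenyl]-3-{[(tert-butyldimethylsilyl)oxy]methyl}-7-methoxy-2,3-dihydro-1-benzofuran-5-carbonitrile
Product: 12 (2R,3S)-3-{[(tert-butyldimethylsilyl)oxy]methyl}-2-(4-hydroxy-3,5-dimethoxyphenyl)-7-methoxy-2,3-dihydro-1-benzofuran-5-carbonitrile
Conditions: H2 (1 atm), 10% Pd/C, EtOAc, rt
Reagents that add atoms: none
Why: Hydrogenolysis of the benzyl aryl ether; under neutral low-pressure conditions the nitrile, the silyl ether and the ring C2–O bond should survive.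

Step 8
Reactants: 12 (2R,3S)-3-{[(tert-butyldimethylsilyl)oxy]methyl}-2-(4-hydroxy-3,5-dimethoxyphenyl)-7-methoxy-2,3-dihydro-1-benzofuran-5-carbonitrile; 13 (R)-4-benzyl-3-(2-chloroacetyl)-1,3-oxazolidin-2-one
Product: 14 (4R)-4-benzyl-3-{[4-((2R,3S)-3-{[(tert-butyldimethylsilyl)oxy]methyl}-5-cyano-7-methoxy-2,3-dihydro-1-benzofuran-2-yl)-2,6-dimethoxyphenoxy]acetyl}-1,3-oxazolidin-2-one
Conditions: K2CO3, NaI (cat.), MeCN, 50 °C
Reagents that add atoms: none
Why: Williamson O-alkylation of the hindered phenoxide at the primary α-chloro carbonyl carbon (Finkelstein activation by iodide).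

Step 9
Reactants: 15 4-hydroxy-3,5-dimethoxybenzonitrile; 13 (R)-4-benzyl-3-(2-chloroacetyl)-1,3-oxazolidin-2-one
Product: 16 (R)-4-benzyl-3-[2-(4-cyano-2,6-dimethoxyphenoxy)acetyl]-1,3-oxazolidin-2-one
Conditions: K2CO3, NaI (cat.), MeCN, 50 °C
Reagents that add atoms: none
Why: Same Williamson O-alkylation; the nitrile masks the ring B aldehyde so that it cannot act as an acceptor in the next step.

Step 10
Reactants: 16 (R)-4-benzyl-3-[2-(4-cyano-2,6-dimethoxyphenoxy)acetyl]-1,3-oxazolidin-2-one; 17 4-[(tert-butyldimethylsilyl)oxy]-3-methoxybenzaldehyde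
Product: 19 (4R)-4-benzyl-3-[(2R,3S)-3-{4-[(tert-butyldimethylsilyl)oxy]-3-methoxyphenyl}-2-(4-cyano-2,6-dimethoxyphenoxy)-3-hydroxypropanoyl]-1,3-oxazolidin-2-one, via dibutylboron enolate 18 (not isolated)
Conditions: Bu2BOTf, i-Pr2NEt, CH2Cl2, −78 → 0 °C; 17, −78 → 0 °C; pH 7 buffer (KH2PO4/K2HPO4), MeOH, H2O2
Reagents that add atoms: none
Why: Evans syn-aldol through the Z boron enolate and a Zimmerman–Traxler chair; the (R)-benzyl auxiliary fixes the ether-bearing carbon in its final configuration and gives the syn (threo) carbinol.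

Step 11
Reactants: 19 the syn-aldol adduct
Product: 20 (4R)-4-benzyl-3-[(2R,3R)-3-{4-[(tert-butyldimethylsilyl)oxy]-3-methoxyphenyl}-2-(4-cyano-2,6-dimethoxyphenoxy)-3-[(4-nitrobenzoyl)oxy]propanoyl]-1,3-oxazolidin-2-one
Conditions: 4-nitrobenzoic acid, PPh3, diisopropyl azodicarboxylate, THF, 0 °C → rt
Reagents that add atoms: 4-nitrobenzoic acid, OC(=O)c1ccc(cc1)[N+](=O)[O-]
Why: Mitsunobu esterification with SN2 inversion at the benzylic carbinol turns the threo adduct into the erythro series required by the target.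

Step 12
Reactants: 20 the inverted 4-nitrobenzoate
Product: 21 4-{[(1R,2S)-1-{4-[(tert-butyldimethylsilyl)oxy]-3-methoxyphenyl}-1,3-dihydroxypropan-2-yl]oxy}-3,5-dimethoxybenzonitrile
Conditions: LiBH4, THF, H2O (1 equiv), 0 °C → rt
Reagents that add atoms: none
Why: Reductive cleavage of the imide to the primary alcohol, with reduction of the 4-nitrobenzoate freeing the benzylic alcohol in the same pot; the aryl nitrile is inert to LiBH4.

Step 13
Reactants: 21 the erythro diol
Product: 22 4-{[(1R,2S)-1,3-bis[(tert-butyldimethylsilyl)oxy]-1-{4-[(tert-butyldimethylsilyl)oxy]-3-methoxyphenyl}propan-2-yl]oxy}-3,5-dimethoxybenzonitrile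
Conditions: TBSOTf, 2,6-lutidine, CH2Cl2, 0 °C
Reagents that add atoms: tert-butyldimethylsilyl trifluoromethanesulfonate, CC(C)(C)[Si](C)(C)OS(=O)(=O)C(F)(F)F
Why: Silylation of both hydroxyls so that the fragment tolerates the boron aldol and the Mitsunobu reaction of the union.

Step 14
Reactants: 22 the tris-silyl nitrile
Product: 23 4-{[(1R,2S)-1,3-bis[(tert-butyldimethylsilyl)oxy]-1-{4-[(tert-butyldimethylsilyl)oxy]-3-methoxyphenyl}propan-2-yl]oxy}-3,5-dimethoxybenzaldehyde
Conditions: i-Bu2AlH, CH2Cl2, −78 °C; aq. KNaC4H4O6 (potassium sodium tartrate)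
Reagents that add atoms: water, O
Why: Partial reduction of the nitrile to the N-aluminio aldimine, hydrolysed to the aldehyde on work-up.

Step 15
Reactants: 14 the ring C imide; 23 the ring A/B aldehyde
Product: 25 Evans syn-aldol adduct of 14 with 23 (acyl chain 2R,3S; full name in the compound list), via dibutylboron enolate 24 (not isolated)
Conditions: Bu2BOTf, i-Pr2NEt, CH2Cl2, −78 → 0 °C; 23, −78 → 0 °C; pH 7 buffer (KH2PO4/K2HPO4), MeOH, H2O2
Reagents that add atoms: none
Why: Evans syn-aldol (Z boron enolate, chair transition state) joins the two halves; the (R)-auxiliary overrides the remote stereocentres, sets the ether-bearing carbon of unit B in its final configuration and gives the syn carbinol.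

Step 16
Reactants: 25 the syn-aldol adduct
Product: 26 the (2R,3R) 4-nitrobenzoate of 25 with inverted benzylic carbon
Conditions: 4-nitrobenzoic acid, PPh3, diisopropyl azodicarboxylate, THF, 0 °C → rt
Reagents that add atoms: 4-nitrobenzoic acid, OC(=O)c1ccc(cc1)[N+](=O)[O-]
Why: Mitsunobu inversion (SN2) at the only free hydroxyl converts unit B from threo to erythro.

Step 17
Reactants: 26 the inverted 4-nitrobenzoate
Product: 27 the diol nitrile (unit B as free (1R,2S) diol; four silyl ethers and the ring D nitrile intact)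
Conditions: LiBH4, THF, H2O (1 equiv), 0 °C → rt
Reagents that add atoms: none
Why: Reductive removal of the auxiliary and of the 4-nitrobenzoate in one pot; nitrile and silyl ethers should be untouched.

Step 18
Reactants: 27 the diol nitrile
Product: 28 the corresponding 2,3-dihydro-1-benzofuran-5-carbaldehyde
Conditions: i-Bu2AlH (excess), CH2Cl2, −78 → −40 °C; aq. KNaC4H4O6 (potassium sodium tartrate)
Reagents that add atoms: water, O
Why: Nitrile-to-aldehyde reduction via the aldimine; the two free hydroxyls only consume extra hydride.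

Step 19
Reactants: 28 the ring D aldehyde
Product: 29 the tetrasilylated (E)-enal
Conditions: (triphenylphosphoranylidene)acetaldehyde, toluene, 80 °C
Reagents that add atoms: (triphenylphosphoranylidene)acetaldehyde, O=CC=P(c1ccccc1)(c1ccccc1)c1ccccc1
Why: Wittig olefination with the stabilised formylmethylene ylide should give the (E)-cinnamaldehyde unit and tolerates free alcohols.

Step 20
Reactants: 29 the tetrasilylated enal
Product: 30 CNP0192639.1
Conditions: HF·pyridine, pyridine, THF, 0 °C → rt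
Reagents that add atoms: none
Why: Buffered fluoride desilylation removes the aryl, benzylic and two primary TBS ethers without acid that could ionise the benzylic alcohols or harm the enal.

**Compound list**

1 | 4-amino-3-methoxybenzonitrile | COc1cc(C#N)ccc1N | starting material
2 | 4-amino-3-iodo-5-methoxybenzonitrile | COc1cc(C#N)cc(I)c1N | intermediate
3 | 4-cyano-2-iodo-6-methoxybenzenediazonium fluoride | COc1cc(C#N)cc(I)c1[N+]#N.[F-] | intermediate
4 | 4-fluoro-3-iodo-5-methoxybenzonitrile | COc1cc(C#N)cc(I)c1F | intermediate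
5 | 4-(benzyloxy)-3,5-dimethoxybenzaldehyde | COc1cc(C=O)cc(OC)c1OCc1ccccc1 | starting material
6 | rac-1-[4-(benzyloxy)-3,5-dimethoxyphenyl]prop-2-en-1-ol | C=CC(O)c1cc(OC)c(OCc2ccccc2)c(OC)c1 | intermediate
7 | (S)-[4-(benzyloxy)-3,5-dimethoxyphenyl][(2R)-oxiran-2-yl]methanol | O[C@@H](c1cc(OC)c(OCc2ccccc2)c(OC)c1)[C@H]1CO1 | intermediate
8 | 4-{(S)-[4-(benzyloxy)-3,5-dimethoxyphenyl][(2R)-oxiran-2-yl]methoxy}-3-iodo-5-methoxybenzonitrile | N#Cc1cc(I)c(O[C@@H](c2cc(OC)c(OCc3ccccc3)c(OC)c2)[C@H]2CO2)c(OC)c1 | intermediate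
9 | aryllithium from 8 (lithium in place of iodine) | N#Cc1cc([Li])c(O[C@@H](c2cc(OC)c(OCc3ccccc3)c(OC)c2)[C@H]2CO2)c(OC)c1 | intermediate
10 | (2R,3S)-2-[4-(benzyloxy)-3,5-dimethoxyphenyl]-3-(hydroxymethyl)-7-methoxy-2,3-dihydro-1-benzofuran-5-carbonitrile | COc1cc(cc(OC)c1OCc1ccccc1)[C@@H]1Oc2c(OC)cc(C#N)cc2[C@H]1CO | intermediate
11 | (2R,3S)-2-[4-(benzyloxy)-3,5-dimethoxyphenyl]-3-{[(tert-butyldimethylsilyl)oxy]methyl}-7-methoxy-2,3-dihydro-1-benzofuran-5-carbonitrile | COc1cc(cc(OC)c1OCc1ccccc1)[C@@H]1Oc2c(OC)cc(C#N)cc2[C@H]1CO[Si](C)(C)C(C)(C)C | intermediate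
12 | (2R,3S)-3-{[(tert-butyldimethylsilyl)oxy]methyl}-2-(4-hydroxy-3,5-dimethoxyphenyl)-7-methoxy-2,3-dihydro-1-benzofuran-5-carbonitrile | COc1cc(cc(OC)c1O)[C@@H]1Oc2c(OC)cc(C#N)cc2[C@H]1CO[Si](C)(C)C(C)(C)C | intermediate
13 | (R)-4-benzyl-3-(2-chloroacetyl)-1,3-oxazolidin-2-one | O=C(CCl)N1[C@H](Cc2ccccc2)COC1=O | starting material
14 | (4R)-4-benzyl-3-{[4-((2R,3S)-3-{[(tert-butyldimethylsilyl)oxy]methyl}-5-cyano-7-methoxy-2,3-dihydro-1-benzofuran-2-yl)-2,6-dimethoxyphenoxy]acetyl}-1,3-oxazolidin-2-one | COc1cc(cc(OC)c1OCC(=O)N1[C@H](Cc2ccccc2)COC1=O)[C@@H]1Oc2c(OC)cc(C#N)cc2[C@H]1CO[Si](C)(C)C(C)(C)C | intermediate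
15 | 4-hydroxy-3,5-dimethoxybenzonitrile | COc1cc(C#N)cc(OC)c1O | starting material
16 | (R)-4-benzyl-3-[2-(4-cyano-2,6-dimethoxyphenoxy)acetyl]-1,3-oxazolidin-2-one | COc1cc(C#N)cc(OC)c1OCC(=O)N1[C@H](Cc2ccccc2)COC1=O | intermediate
17 | 4-[(tert-butyldimethylsilyl)oxy]-3-methoxybenzaldehyde | COc1cc(C=O)ccc1O[Si](C)(C)C(C)(C)C | starting material
18 | (Z)-dibutylboron enolate of 16 | CCCCB(CCCC)O/C(=C\Oc1c(OC)cc(C#N)cc1OC)N1[C@H](Cc2ccccc2)COC1=O | intermediate
19 | (4R)-4-benzyl-3-[(2R,3S)-3-{4-[(tert-butyldimethylsilyl)oxy]-3-methoxyphenyl}-2-(4-cyano-2,6-dimethoxyphenoxy)-3-hydroxypropanoyl]-1,3-oxazolidin-2-one | COc1cc(ccc1O[Si](C)(C)C(C)(C)C)[C@H](O)[C@H](C(=O)N1[C@H](Cc2ccccc2)COC1=O)Oc1c(OC)cc(C#N)cc1OC | intermediate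
20 | (4R)-4-benzyl-3-[(2R,3R)-3-{4-[(tert-butyldimethylsilyl)oxy]-3-methoxyphenyl}-2-(4-cyano-2,6-dimethoxyphenoxy)-3-[(4-nitrobenzoyl)oxy]propanoyl]-1,3-oxazolidin-2-one | COc1cc(ccc1O[Si](C)(C)C(C)(C)C)[C@@H](OC(=O)c1ccc(cc1)[N+](=O)[O-])[C@H](C(=O)N1[C@H](Cc2ccccc2)COC1=O)Oc1c(OC)cc(C#N)cc1OC | intermediate
21 | 4-{[(1R,2S)-1-{4-[(tert-butyldimethylsilyl)oxy]-3-methoxyphenyl}-1,3-dihydroxypropan-2-yl]oxy}-3,5-dimethoxybenzonitrile | COc1cc(ccc1O[Si](C)(C)C(C)(C)C)[C@@H](O)[C@H](CO)Oc1c(OC)cc(C#N)cc1OC | intermediate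
22 | 4-{[(1R,2S)-1,3-bis[(tert-butyldimethylsilyl)oxy]-1-{4-[(tert-butyldimethylsilyl)oxy]-3-methoxyphenyl}propan-2-yl]oxy}-3,5-dimethoxybenzonitrile | COc1cc(ccc1O[Si](C)(C)C(C)(C)C)[C@@H](O[Si](C)(C)C(C)(C)C)[C@H](CO[Si](C)(C)C(C)(C)C)Oc1c(OC)cc(C#N)cc1OC | intermediate
23 | 4-{[(1R,2S)-1,3-bis[(tert-butyldimethylsilyl)oxy]-1-{4-[(tert-butyldimethylsilyl)oxy]-3-methoxyphenyl}propan-2-yl]oxy}-3,5-dimethoxybenzaldehyde | COc1cc(ccc1O[Si](C)(C)C(C)(C)C)[C@@H](O[Si](C)(C)C(C)(C)C)[C@H](CO[Si](C)(C)C(C)(C)C)Oc1c(OC)cc(C=O)cc1OC | intermediate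
24 | (Z)-dibutylboron enolate of 14 | CCCCB(CCCC)O/C(=C\Oc1c(OC)cc(cc1OC)[C@@H]1Oc2c(OC)cc(C#N)cc2[C@H]1CO[Si](C)(C)C(C)(C)C)N1[C@H](Cc2ccccc2)COC1=O | intermediate
25 | (4R)-4-benzyl-3-[(2R,3S)-3-(4-{[(1R,2S)-1,3-bis(TBS-oxy)-1-(4-TBS-oxy-3-methoxyphenyl)propan-2-yl]oxy}-3,5-dimethoxyphenyl)-2-[4-((2R,3S)-3-(TBS-oxymethyl)-5-cyano-7-methoxy-2,3-dihydro-1-benzofuran-2-yl)-2,6-dimethoxyphenoxy]-3-hydroxypropanoyl]-1,3-oxazolidin-2-one | COc1cc([C@@H](O[Si](C)(C)C(C)(C)C)[C@H](CO[Si](C)(C)C(C)(C)C)Oc2c(OC)cc([C@H](O)[C@H](C(=O)N3[C@H](Cc4ccccc4)COC3=O)Oc3c(OC)cc([C@@H]4Oc5c(OC)cc(C#N)cc5[C@H]4CO[Si](C)(C)C(C)(C)C)cc3OC)cc2OC)ccc1O[Si](C)(C)C(C)(C)C | intermediate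
26 | the (2R,3R)-3-[(4-nitrobenzoyl)oxy] analogue of 25 (benzylic carbon of unit B inverted) | COc1cc([C@@H](O[Si](C)(C)C(C)(C)C)[C@H](CO[Si](C)(C)C(C)(C)C)Oc2c(OC)cc([C@@H](OC(=O)c3ccc(cc3)[N+](=O)[O-])[C@H](C(=O)N3[C@H](Cc4ccccc4)COC3=O)Oc3c(OC)cc([C@@H]4Oc5c(OC)cc(C#N)cc5[C@H]4CO[Si](C)(C)C(C)(C)C)cc3OC)cc2OC)ccc1O[Si](C)(C)C(C)(C)C | intermediate
27 | (2R,3S)-2-(4-{[(1R,2S)-1-(4-{[(1R,2S)-1,3-bis(TBS-oxy)-1-(4-TBS-oxy-3-methoxyphenyl)propan-2-yl]oxy}-3,5-dimethoxyphenyl)-1,3-dihydroxypropan-2-yl]oxy}-3,5-dimethoxyphenyl)-3-(TBS-oxymethyl)-7-methoxy-2,3-dihydro-1-benzofuran-5-carbonitrile | COc1cc([C@@H](O[Si](C)(C)C(C)(C)C)[C@H](CO[Si](C)(C)C(C)(C)C)Oc2c(OC)cc([C@@H](O)[C@H](CO)Oc3c(OC)cc([C@@H]4Oc5c(OC)cc(C#N)cc5[C@H]4CO[Si](C)(C)C(C)(C)C)cc3OC)cc2OC)ccc1O[Si](C)(C)C(C)(C)C | intermediate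
28 | the 5-carbaldehyde corresponding to nitrile 27 | COc1cc([C@@H](O[Si](C)(C)C(C)(C)C)[C@H](CO[Si](C)(C)C(C)(C)C)Oc2c(OC)cc([C@@H](O)[C@H](CO)Oc3c(OC)cc([C@@H]4Oc5c(OC)cc(C=O)cc5[C@H]4CO[Si](C)(C)C(C)(C)C)cc3OC)cc2OC)ccc1O[Si](C)(C)C(C)(C)C | intermediate
29 | the (E)-prop-2-enal from 28 (four TBS ethers: ring A phenol, unit A benzylic and primary oxygens, dihydrofuran CH2O) | COc1cc([C@@H](O[Si](C)(C)C(C)(C)C)[C@H](CO[Si](C)(C)C(C)(C)C)Oc2c(OC)cc([C@@H](O)[C@H](CO)Oc3c(OC)cc([C@@H]4Oc5c(OC)cc(/C=C/C=O)cc5[C@H]4CO[Si](C)(C)C(C)(C)C)cc3OC)cc2OC)ccc1O[Si](C)(C)C(C)(C)C | intermediate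
30 | CNP0192639.1, (E)-3-[(2R,3S)-2-(4-{[(1R,2S)-1-(4-{[(1R,2S)-1,3-dihydroxy-1-(4-hydroxy-3-methoxyphenyl)propan-2-yl]oxy}-3,5-dimethoxyphenyl)-1,3-dihydroxypropan-2-yl]oxy}-3,5-dimethoxyphenyl)-3-(hydroxymethyl)-7-methoxy-2,3-dihydro-1-benzofuran-5-yl]prop-2-enal | COc1cc([C@@H](O)[C@H](CO)Oc2c(OC)cc([C@@H](O)[C@H](CO)Oc3c(OC)cc([C@@H]4Oc5c(OC)cc(/C=C/C=O)cc5[C@H]4CO)cc3OC)cc2OC)ccc1O | target

**Step count and risks**

Total steps: 20. Longest linear sequence: 12 steps (steps 3–8 and 15–20 from 5; the chains from 1 and from 15 are equally long).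

The three steps most likely to fail:

Step 5. The epoxy alkoxide may isomerise by Payne rearrangement before it is arylated. After the exchange the aryllithium may abstract the benzylic proton, open the epoxide at its CH2 terminus (6-endo) or add to the nitrile. The fallback replaces the anionic epoxide opening by a radical ring closure and sets out from 6 and 4. A kinetic resolution of 6 with the enantiomeric tartrate (Ti(OiPr)4, D-(−)-diisopropyl tartrate, t-BuOOH) would leave the slow-reacting enantiomer (R)-1-[4-(benzyloxy)-3,5-dimethoxyphenyl]prop-2-en-1-ol F1. Its potassium alkoxide would undergo the same SNAr reaction with 4 to give 4-({(1R)-1-[4-(benzyloxy)-3,5-dimethoxyphenyl]prop-2-en-1-yl}oxy)-3-iodo-5-methoxybenzonitrile F2, which has no epoxide and hence no Payne pathway. An aryl-radical 5-exo-trig cyclization with oxygen trapping (Bu3SnH, dry air, toluene; then PPh3) should then form the C3a–C3 bond and the hydroxymethyl group, trans by the chair-like Beckwith transition state, and comes back to the route at 10.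

Step 16 (the same operation as step 11, here on the most valuable material). The electron-rich benzylic oxyphosphonium ion may ionise, giving retention or scrambling at the carbinol, or eliminate to the α-aryloxy cinnamoyl imide. The fallback makes the erythro unit directly by an anti-aldol and sets out from 12 and 23. Alkylation of 12 with the enantiomeric reagent (S)-4-benzyl-3-(2-chloroacetyl)-1,3-oxazolidin-2-one (K2CO3, NaI) would give the (4S)-imide diastereomer of 14, F3. A magnesium-halide-catalysed anti-aldol with 23 (MgCl2, Et3N, Me3SiCl, EtOAc) proceeds through the chelated magnesium enolate, which reacts on the face opposite to that of the boron enolate, so the (S)-auxiliary should set the same ether-bearing carbon and give the anti adduct as its trimethylsilyl ether F4. LiBH4 reduction and mild acidic methanolysis then come back to the route at 27.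

Step 2. The diazonium ion flanked by iodine and methoxy may undergo hydro- or hydroxy-dediazoniation and tar formation instead of fluorination. The fallback avoids making the C–F bond and sets out from 2. Diazotisation (NaNO2, HBF4) and nitro-dediazoniation (NaNO2, copper powder, Sandmeyer-type) would give 3-iodo-5-methoxy-4-nitrobenzonitrile F5. Its nitro group is para to the nitrile and twisted out of conjugation by its two ortho neighbours, so it should serve as the SNAr nucleofuge in step 5 in place of fluoride; the fallback comes back to the route at 8 and from there at 10.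

Further compounds
F1 | step 5 | (R)-1-[4-(benzyloxy)-3,5-dimethoxyphenyl]prop-2-en-1-ol | C=C[C@@H](O)c1cc(OC)c(OCc2ccccc2)c(OC)c1
F2 | step 5 | 4-({(1R)-1-[4-(benzyloxy)-3,5-dimethoxyphenyl]prop-2-en-1-yl}oxy)-3-iodo-5-methoxybenzonitrile | N#Cc1cc(I)c(O[C@@H](c2cc(OC)c(OCc3ccccc3)c(OC)c2)C=C)c(OC)c1
F3 | step 16 | (4S)-4-benzyl-3-{[4-((2R,3S)-3-{[(tert-butyldimethylsilyl)oxy]methyl}-5-cyano-7-methoxy-2,3-dihydro-1-benzofuran-2-yl)-2,6-dimethoxyphenoxy]acetyl}-1,3-oxazolidin-2-one | COc1cc(cc(OC)c1OCC(=O)N1[C@@H](Cc2ccccc2)COC1=O)[C@@H]1Oc2c(OC)cc(C#N)cc2[C@H]1CO[Si](C)(C)C(C)(C)C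
F4 | step 16 | anti-aldol adduct of F3 with 23 as trimethylsilyl ether ((4S)-auxiliary; acyl chain 2R,3R; erythro) | COc1cc([C@@H](O[Si](C)(C)C(C)(C)C)[C@H](CO[Si](C)(C)C(C)(C)C)Oc2c(OC)cc([C@@H](O[Si](C)(C)C)[C@H](C(=O)N3[C@@H](Cc4ccccc4)COC3=O)Oc3c(OC)cc([C@@H]4Oc5c(OC)cc(C#N)cc5[C@H]4CO[Si](C)(C)C(C)(C)C)cc3OC)cc2OC)ccc1O[Si](C)(C)C(C)(C)C
F5 | step 2 | 3-iodo-5-methoxy-4-nitrobenzonitrile | COc1cc(C#N)cc(I)c1[N+](=O)[O-]
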